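**Retrosynthetic overview**
1. The carbon sources are caffeic acid 1 (silylated via 2 to the oxidation-proof dienophile 3) and natural (R)-rosmarinic acid 4. Compound 4 already holds the lactate stereocentre, the E-acrylate and the latent diene ring.
2. The key disconnection is a retro-[4+2] of the bicyclo[2.2.2]octenedione across C2–Cα and C5–Cβ: a free, unmasked o-quinone as carbodiene plus an E-cinnamic acid. (Caffeoyl ring of 4: C1 bears the side chain, C3/C4 the oxygens. Cα/Cβ are the alkene carbons of 3.)
3. The quinone is not masked and 4 is not protected. Both catechols are oxidised (bis-o-quinone 5), only the acrylate-activated quinone cycloadds (6), and the spectator quinone is then reduced back (7).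
4. Ring order: the two new six-membered rings of the bicycle close together in that one cycloaddition, with all four ring stereocentres. No other ring is formed, and desilylation gives 8.

Assumption: commercial rosmarinic acid is the natural (R)-enantiomer, and the two facial diastereomers from step 2 are assigned by converting each to 8 and comparing rotation and CD with the natural product.

Step 1
Reactants: 1 caffeic acid
Product: 3 (E)-3,4-bis(tert-butyldimethylsilyloxy)cinnamic acid, via tris-TBS caffeate 2 (not isolated)
Conditions: TBSCl (3.5 equiv), imidazole (7 equiv), DMF, rt, 12 h; then AcOH/THF/H2O 3:1:1, rt, 1 h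
Reagents that add atoms: tert-butyldimethylsilyl chloride (TBSCl), CC(C)(C)[Si](C)(C)Cl
Why: Standard silyl ether formation (TBSCl/imidazole) caps both phenols and the acid, and mild acidic hydrolysis then cleaves only the far more labile silyl ester while the acid-stable aryl TBS ethers stay, with no stereocentre formed and the E-alkene retained.

Step 2
Reactants: 4 (R)-rosmarinic acid; 3 (E)-3,4-bis(tert-butyldimethylsilyloxy)cinnamic acid
Product: 7 yunnaneic acid C bis-TBS ether, via rosmarinic acid bis-o-quinone 5 (not isolated), via cycloadduct quinone 6 (not isolated)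
Conditions: PhI(OAc)2 (2.05 equiv), MeCN, −20 °C, 15 min; 3 (3 equiv), 0 °C to rt, dark, N2, 12–24 h (LC-MS control); L-ascorbic acid (1.5 equiv), H2O, 0 °C; preparative C18 HPLC
Reagents that add atoms: none
Why: Proposed new method: PhI(OAc)2 turns both catechols of 4 into o-quinones so that no free catechol is left to shuffle the redox state, and the acrylate-bearing quinone (lower LUMO, its C2 being the δ-position of both the C4 ketone and the ester) should outrun the alkyl quinone in an inverse-electron-demand Diels–Alder reaction as C2/C5 carbodiene with the electron-rich, non-oxidisable styrene 3 (nucleophilic Cα to C2, benzylic Cβ to C5), the E-alkene fixing the trans acid/aryl pair and the aryl-endo, carboxyl-over-the-dicarbonyl transition state fixing the relative configuration of all four new centres, after which ascorbic acid reduces only the surviving conjugated o-quinone and not the bridged non-conjugated diketone; the remote (R) centre gives little facial bias, so the (1R,2R,3S,4R) isomer 7 is separated from its core-epimeric diastereomer by HPLC; the closest known chemistry is the thermal [4+2] cycloaddition of o-benzoquinones with styrenes to bicyclo[2.2.2]octenediones.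

Step 3
Reactants: 7 yunnaneic acid C bis-TBS ether
Product: 8 yunnaneic acid C
Conditions: Et3N·3HF (5 equiv), MeCN, 0 °C to rt, dark, 3 h; C18 chromatography (H2O/MeCN, 0.1% HCO2H)
Reagents that add atoms: none
Why: Fluoride-mediated desilylation (strong Si–F bond) with the mildly acidic Et3N·3HF frees both phenols without base, so benzilic-type rearrangement of the 1,2-diketone, cleavage of the lactate ester and epimerisation at C2 or at the lactate centre are avoided and no stereocentre is touched.

**Compound list**
1 | caffeic acid, (E)-3-(3,4-dihydroxyphenyl)prop-2-enoic acid | O=C(O)/C=C/c1ccc(O)c(O)c1 | starting material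
2 | tert-butyldimethylsilyl (E)-3-[3,4-bis(tert-butyldimethylsilyloxy)phenyl]prop-2-enoate (tris-TBS caffeate) | CC(C)(C)[Si](C)(C)OC(=O)/C=C/c1ccc(O[Si](C)(C)C(C)(C)C)c(O[Si](C)(C)C(C)(C)C)c1 | intermediate
3 | (E)-3-[3,4-bis(tert-butyldimethylsilyloxy)phenyl]prop-2-enoic acid | O=C(O)/C=C/c1ccc(O[Si](C)(C)C(C)(C)C)c(O[Si](C)(C)C(C)(C)C)c1 | intermediate
4 | (R)-rosmarinic acid, (R)-2-[(E)-caffeoyloxy]-3-(3,4-dihydroxyphenyl)propanoic acid | O=C(/C=C/c1ccc(O)c(O)c1)O[C@H](Cc1ccc(O)c(O)c1)C(=O)O | starting material
5 | rosmarinic acid bis-o-quinone: both catechol rings of 4 oxidised to 3,4-dioxocyclohexa-1,5-dienyl rings, (R) centre and E-alkene kept | O=C(/C=C/C1=CC(=O)C(=O)C=C1)O[C@H](CC1=CC(=O)C(=O)C=C1)C(=O)O | intermediate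
6 | cycloadduct quinone: (1R,2R,3S,4R)-7,8-dioxobicyclo[2.2.2]oct-5-ene, 2-CO2H syn to the diketone bridge, 3-[3,4-bis(TBSO)phenyl] syn to the alkene bridge, C6 bearing the E-acrylate of the (R)-lactic acid whose ring is still the o-quinone | O=C(/C=C/C1=C[C@H]2C(=O)C(=O)[C@@H]1[C@H](C(=O)O)[C@H]2c1ccc(O[Si](C)(C)C(C)(C)C)c(O[Si](C)(C)C(C)(C)C)c1)O[C@H](CC1=CC(=O)C(=O)C=C1)C(=O)O | intermediate
7 | yunnaneic acid C bis-TBS ether: as 6 but with the lactate ring reduced back to the catechol | O=C(/C=C/C1=C[C@H]2C(=O)C(=O)[C@@H]1[C@H](C(=O)O)[C@H]2c1ccc(O[Si](C)(C)C(C)(C)C)c(O[Si](C)(C)C(C)(C)C)c1)O[C@H](Cc1ccc(O)c(O)c1)C(=O)O | intermediate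
8 | yunnaneic acid C, (1R,2R,3S,4R)-6-{(E)-3-[(1R)-1-carboxy-2-(3,4-dihydroxyphenyl)ethoxy]-3-oxoprop-1-enyl}-3-(3,4-dihydroxyphenyl)-7,8-dioxobicyclo[2.2.2]oct-5-ene-2-carboxylic acid | O=C(/C=C/C1=C[C@H]2C(=O)C(=O)[C@@H]1[C@H](C(=O)O)[C@H]2c1ccc(O)c(O)c1)O[C@H](Cc1ccc(O)c(O)c1)C(=O)O | target

**Step count**
- Total steps: 3.
- Longest linear sequence: 3 (1 → 3 → 7 → 8). The branch from 4 is 2 steps long.

**Steps most likely to fail**

**1. Step 2.**
- The spectator alkyl o-quinone may tautomerise, dimerise or compete for 3.
- The bimolecular cycloaddition of a 1,2-disubstituted push–pull alkene may lose to other pathways. These are quinone self-dimerisation, hetero-[4+2] to a benzodioxane, and [3+2] closure to a dihydrobenzofuran.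
- Facial control is absent.

The fallback gives up redox masking for silyl masking. It sets out from 4 and comes back at 8. TBSCl/imidazole in DMF gives penta-TBS rosmarinate F1. Catalytic LiOAc in moist DMF at rt cleaves the silyl ester. Because aryl silyl ethers leave faster the more acidic the phenol, it also removes only the two silyl ethers on the acrylate-conjugated ring. This gives lactate-ring bis-TBS rosmarinic acid F2. One equivalent of PhI(OAc)2 in CH2Cl2 gives the single mono-o-quinone F3. With no second quinone in the flask, F3 can be held with excess 3 at 40 °C or under 10 kbar. This gives tetra-TBS yunnaneic acid C F4, whose diastereomers are separated on silica. Et3N·3HF as in step 3 then delivers 8.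

**2. Step 3.** The polar, light- and base-sensitive triacid may not survive fluoride treatment and the isolation that follows.

The fallback makes a separate deprotection unnecessary. It sets out from 1 and comes back at 8. Hexamethyldisilazane (cat. TMSCl, neat, 80 °C, then evaporation) gives tris-TMS caffeate F5, which replaces 3 in step 2. With 5 it gives the TMS-protected cycloadduct quinone F6. Anhydrous acetic acid cannot strip aryl TMS ethers, because silicon prefers the less acidic oxygen. The aqueous ascorbic acid quench both reduces the spectator quinone and hydrolyses the three TMS groups, giving 8 directly. This variant is held in reserve because TMS ethers leave little margin for adventitious water during the cycloaddition.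

**3. Step 1.** Hydrolysis of silyl ester 2 may also strip the labile silyl ether para to the acrylate.

The fallback protects the acid orthogonally. It sets out from 1 and comes back at 3. Allyl bromide with KHCO3 in DMF alkylates only the carboxylate, giving allyl caffeate F7. TBSCl/imidazole gives allyl 3,4-bis(TBSO)cinnamate F8. Catalytic Pd(PPh3)4 with morpholine in THF (Tsuji–Trost deallylation, neutral) releases 3.

**Further compounds**
F1 | step 2 | penta-TBS rosmarinate | O=C(/C=C/c1ccc(O[Si](C)(C)C(C)(C)C)c(O[Si](C)(C)C(C)(C)C)c1)O[C@H](Cc1ccc(O[Si](C)(C)C(C)(C)C)c(O[Si](C)(C)C(C)(C)C)c1)C(=O)O[Si](C)(C)C(C)(C)C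
F2 | step 2 | lactate-ring bis-TBS rosmarinic acid | O=C(/C=C/c1ccc(O)c(O)c1)O[C@H](Cc1ccc(O[Si](C)(C)C(C)(C)C)c(O[Si](C)(C)C(C)(C)C)c1)C(=O)O
F3 | step 2 | mono-o-quinone | O=C(/C=C/C1=CC(=O)C(=O)C=C1)O[C@H](Cc1ccc(O[Si](C)(C)C(C)(C)C)c(O[Si](C)(C)C(C)(C)C)c1)C(=O)O
F4 | step 2 | tetra-TBS yunnaneic acid C | O=C(/C=C/C1=C[C@H]2C(=O)C(=O)[C@@H]1[C@H](C(=O)O)[C@H]2c1ccc(O[Si](C)(C)C(C)(C)C)c(O[Si](C)(C)C(C)(C)C)c1)O[C@H](Cc1ccc(O[Si](C)(C)C(C)(C)C)c(O[Si](C)(C)C(C)(C)C)c1)C(=O)O
F5 | step 3 | tris-TMS caffeate | C[Si](C)(C)OC(=O)/C=C/c1ccc(O[Si](C)(C)C)c(O[Si](C)(C)C)c1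
F6 | step 3 | TMS-protected cycloadduct quinone | O=C(/C=C/C1=C[C@H]2C(=O)C(=O)[C@@H]1[C@H](C(=O)O[Si](C)(C)C)[C@H]2c1ccc(O[Si](C)(C)C)c(O[Si](C)(C)C)c1)O[C@H](CC1=CC(=O)C(=O)C=C1)C(=O)O
F7 | step 1 | allyl caffeate | C=CCOC(=O)/C=C/c1ccc(O)c(O)c1
F8 | step 1 | allyl 3,4-bis(TBSO)cinnamate | C=CCOC(=O)/C=C/c1ccc(O[Si](C)(C)C(C)(C)C)c(O[Si](C)(C)C(C)(C)C)c1
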